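## Retrosynthetic overview

1. Target 26 ⇐ acid-induced loss of the C4 silyloxy group (creating C3=C4) and of the MOM group from the all-cis tetralin 24; C3 and C4 are sacrificial control centres.
2. 24 ⇐ syn-hydrogenation of the tetrasubstituted C1=C2 alkene 22 (sets C1 and C2 cis) ⇐ Suzuki coupling of enol triflate 17 with ring B boronate 21.
3. 17 ⇐ tetralone 15 ⇐ Parham cyclisation of an ortho-lithiated arene onto a Weinreb amide (C1–C8a bond). Ring C is the only ring formed; rings A and B are bought as syringaldehyde and 2,6-dimethoxyphenol.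
4. Open chain 12 ⇐ key C3–C4 bond: intermolecular asymmetric carbonyl crotylation of bromo aldehyde 3 with (E)-crotyl-B(Ipc)2, which sets C3/C4 anti and is the source of all absolute configuration.

Convention: skeleton locants are those of the target (C1 bears ring B, C2 and C3 bear the methyls, C4 is the carbon next to C4a, C5–C8 belong to ring A). The target is (1S,2S), with the aryl group and the C2 methyl cis.

## Route

Step 1
Reactants: 1 syringaldehyde (4-hydroxy-3,5-dimethoxybenzaldehyde)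
Product: 2 3,5-dimethoxy-4-(methoxymethoxy)benzaldehyde
Conditions: MOMCl, i-Pr2NEt, CH2Cl2, 0 °C → rt
Reagents that add atoms: chloromethyl methyl ether, COCCl
Why: Williamson-type O-alkylation (MOM protection) of the only acidic OH; the acetal survives every later base, organolithium and hydrogenation step.

Step 2
Reactants: 2 3,5-dimethoxy-4-(methoxymethoxy)benzaldehyde
Product: 3 2-bromo-3,5-dimethoxy-4-(methoxymethoxy)benzaldehyde
Conditions: NBS (1.05 equiv), DMF, rt
Reagents that add atoms: N-bromosuccinimide, O=C1CCC(=O)N1Br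
Why: Electrophilic aromatic bromination; the two free ring positions are equivalent and activated ortho/para by the flanking methoxy groups, so one bromine enters next to the formyl group (future C8a).

Step 3
Reactants: 3 2-bromo-3,5-dimethoxy-4-(methoxymethoxy)benzaldehyde
Product: 5 (1S,2S)-1-[2-bromo-3,5-dimethoxy-4-(methoxymethoxy)phenyl]-2-methylbut-3-en-1-ol (anti), via borinate ester 4 (not isolated)
Conditions: trans-2-butene, KOt-Bu, n-BuLi, THF, −45 °C; (−)-Ipc2BOMe, −78 °C; BF3·OEt2; then 3, −78 °C; then NaOH, H2O2, 0 °C → rt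
Reagents that add atoms: (E)-crotyldiisopinocampheylborane (made in the flask from trans-2-butene and (−)-Ipc2BOMe), C/C=C/CB([C@@H]1C[C@@H]2C[C@H]([C@H]1C)C2(C)C)[C@@H]1C[C@@H]2C[C@H]([C@H]1C)C2(C)C
Why: Brown asymmetric crotylboration (carbonyl allylation) through a closed chair transition state, in which the (E)-crotyl geometry gives the anti relationship and the (+)-α-pinene-derived Ipc groups select the aldehyde face leading to the (S)-carbinol, so C4 (S) and C3 (S) are set together (typically ≥ 90% ee, anti:syn > 95:5).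

Step 4
Reactants: 5 (1S,2S)-1-[2-bromo-3,5-dimethoxy-4-(methoxymethoxy)phenyl]-2-methylbut-3-en-1-ol
Product: 6 {[(1S,2S)-1-[2-bromo-3,5-dimethoxy-4-(methoxymethoxy)phenyl]-2-methylbut-3-en-1-yl]oxy}(tert-butyl)dimethylsilane
Conditions: TBSCl, imidazole, DMF, 40 °C
Reagents that add atoms: tert-butyldimethylsilyl chloride, CC(C)(C)[Si](C)(C)Cl
Why: Silyl ether formation on the secondary benzylic alcohol; the bulky C4–OTBS group later shields one face of ring C and finally serves as the leaving group.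

Step 5
Reactants: 6 the TBS ether of 5
Product: 8 (3S,4S)-4-[2-bromo-3,5-dimethoxy-4-(methoxymethoxy)phenyl]-4-[(tert-butyldimethylsilyl)oxy]-3-methylbutan-1-ol, via B-alkyl-9-borabicyclononane 7 (not isolated)
Conditions: 9-BBN, THF, 0 °C → rt; then NaOH, H2O2, 0 °C
Reagents that add atoms: hydrogen peroxide, OO
Why: Anti-Markovnikov hydroboration–oxidation of the terminal alkene puts oxygen on the terminal carbon (future C1) without touching the two stereocentres or the aryl bromide.

Step 6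
Reactants: 8 (3S,4S)-4-aryl-4-(TBS-oxy)-3-methylbutan-1-ol
Product: 9 (3S,4S)-4-[2-bromo-3,5-dimethoxy-4-(methoxymethoxy)phenyl]-4-[(tert-butyldimethylsilyl)oxy]-3-methylbutanoic acid
Conditions: TEMPO (cat.), PhI(OAc)2, MeCN/H2O (1:1), rt
Reagents that add atoms: water, O
Why: Oxoammonium (TEMPO)-catalysed oxidation of the primary alcohol through the aldehyde hydrate to the acid under near-neutral conditions that spare the silyl ether and the MOM acetal.

Step 7
Reactants: 9 (3S,4S)-4-aryl-4-(TBS-oxy)-3-methylbutanoic acid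
Product: 10 (3S,4S)-4-[2-bromo-3,5-dimethoxy-4-(methoxymethoxy)phenyl]-4-[(tert-butyldimethylsilyl)oxy]-N-methoxy-N,3-dimethylbutanamide
Conditions: MeNH(OMe)·HCl, EDC·HCl, HOBt, i-Pr2NEt, CH2Cl2, 0 °C → rt
Reagents that add atoms: N,O-dimethylhydroxylamine hydrochloride, CNOC.Cl
Why: Carbodiimide-mediated amide coupling gives the Weinreb amide that will act as a mono-acylating electrophile in the ring closure.

Step 8
Reactants: 10 the Weinreb amide
Product: 12 (3S,4S)-4-[2-bromo-3,5-dimethoxy-4-(methoxymethoxy)phenyl]-4-[(tert-butyldimethylsilyl)oxy]-N-methoxy-N,2,3-trimethylbutanamide (both C2 epimers), via lithium enolate 11 (not isolated)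
Conditions: LiN(i-Pr)2, THF, −78 °C; MeI, −78 → −40 °C
Reagents that add atoms: iodomethane, CI
Why: Amide enolate alkylation installs the C2 methyl; the new centre is formed unselectively, which does not matter because C2 becomes sp2 in step 10 and is re-set in step 15.

Step 9
Reactants: 12 the α-methyl Weinreb amide
Product: 15 (3S,4S)-4-[(tert-butyldimethylsilyl)oxy]-6,8-dimethoxy-7-(methoxymethoxy)-2,3-dimethyl-3,4-dihydronaphthalen-1(2H)-one (C2 epimers), via aryllithium 13 (not isolated), via tetrahedral lithium hemiaminal alkoxide 14 (not isolated)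
Conditions: t-BuLi (2.1 equiv), THF, −78 °C; then aq. NH4Cl
Reagents that add atoms: none
Why: Parham cyclisation, in which bromine–lithium exchange outruns attack on the amide and the aryllithium then closes ring C by 6-exo acyl substitution on the Weinreb amide; the chelated adduct prevents over-addition and the bromine position fixes the C1–C8a regiochemistry.

Step 10
Reactants: 15 the tetralone
Product: 17 (3S,4S)-4-[(tert-butyldimethylsilyl)oxy]-6,8-dimethoxy-7-(methoxymethoxy)-2,3-dimethyl-3,4-dihydronaphthalen-1-yl trifluoromethanesulfonate, via potassium enolate 16 (not isolated)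
Conditions: KN(SiMe3)2, THF, −78 °C; PhNTf2, −78 → 0 °C
Reagents that add atoms: N-phenylbis(trifluoromethanesulfonimide), O=S(=O)(N(c1ccccc1)S(=O)(=O)C(F)(F)F)C(F)(F)F
Why: Enolate O-sulfonylation (enol triflate formation) is regiospecific because C2 is the only α-carbon, and it merges both C2 epimers into one C1=C2 alkene.

Step 11
Reactants: 18 2,6-dimethoxyphenol
Product: 19 4-bromo-2,6-dimethoxyphenol
Conditions: NBS, NaH (1 mol %), CHCl3, −45 °C → rt
Reagents that add atoms: N-bromosuccinimide, O=C1CCC(=O)N1Br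
Why: Electrophilic aromatic bromination directed para to the phenol (both ortho positions are blocked by methoxy groups) at low temperature.

Step 12
Reactants: 19 4-bromo-2,6-dimethoxyphenol
Product: 20 2-(benzyloxy)-5-bromo-1,3-dimethoxybenzene
Conditions: BnBr, K2CO3, DMF, 60 °C
Reagents that add atoms: benzyl bromide, BrCc1ccccc1
Why: Williamson ether synthesis; the benzyl group masks the ring B phenol and is removed for free in step 15.

Step 13
Reactants: 20 2-(benzyloxy)-5-bromo-1,3-dimethoxybenzene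
Product: 21 2-[4-(benzyloxy)-3,5-dimethoxyphenyl]-4,4,5,5-tetramethyl-1,3,2-dioxaborolane
Conditions: B2pin2, Pd(dppf)Cl2 (3 mol %), KOAc, 1,4-dioxane, 90 °C
Reagents that add atoms: bis(pinacolato)diboron, CC1(C)OB(OC1(C)C)B1OC(C)(C)C(C)(C)O1
Why: Miyaura borylation of an unhindered, electron-rich aryl bromide.

Step 14
Reactants: 17 the enol triflate; 21 the ring B pinacol boronate
Product: 22 (3S,4S)-1-[4-(benzyloxy)-3,5-dimethoxyphenyl]-4-[(tert-butyldimethylsilyl)oxy]-6,8-dimethoxy-7-(methoxymethoxy)-2,3-dimethyl-3,4-dihydronaphthalene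
Conditions: Pd(OAc)2 (5 mol %), SPhos (10 mol %), K3PO4, toluene/H2O (10:1), 80 °C
Reagents that add atoms: none
Why: Suzuki–Miyaura coupling of the enol triflate with an aryl boronate that has no ortho substituents, using a bulky biarylphosphine to cope with the tetrasubstituted, peri-methoxy-flanked triflate; C3 and C4 are untouched.

Step 15
Reactants: 22 the 1-aryl-3,4-dihydronaphthalene
Product: 24 4-[(1S,2S,3S,4S)-4-[(tert-butyldimethylsilyl)oxy]-6,8-dimethoxy-7-(methoxymethoxy)-2,3-dimethyl-1,2,3,4-tetrahydronaphthalen-1-yl]-2,6-dimethoxyphenol (all-cis), via debenzylated alkene 23 (not isolated)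
Conditions: H2 (4 bar), 10% Pd/C, EtOAc, rt
Reagents that add atoms: none
Why: Heterogeneous catalytic hydrogenation delivers both hydrogens to one face, which forces ring B and the C2 methyl cis, and that face is the one opposite the cis C3-methyl/C4-OTBS pair (1,2-allylic strain holds the C3 methyl pseudoaxial), giving the (1S,2S) centres; the benzyl ether is hydrogenolysed in the same operation and any wrong-face product is a separable diastereomer.

Step 16
Reactants: 24 the all-cis tetralin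
Product: 26 4-[(1S,2S)-7-hydroxy-6,8-dimethoxy-2,3-dimethyl-1,2-dihydronaphthalen-1-yl]-2,6-dimethoxyphenol (target), via dihydronaphthalene MOM ether 25 (not isolated)
Conditions: 3 M aq. HCl, THF, 50 °C
Reagents that add atoms: none
Why: Acid-mediated E1 elimination and acetal hydrolysis, in which the electron-rich benzylic C4–O bond ionises and the cation loses its only β-hydrogen (C3–H) to give the conjugated C3=C4 alkene while the MOM group is cleaved; C1 and C2 take no part and keep their configuration.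

## Compound list

1 | syringaldehyde | COc1cc(C=O)cc(OC)c1O | starting material
2 | 3,5-dimethoxy-4-(methoxymethoxy)benzaldehyde | COCOc1c(OC)cc(C=O)cc1OC | intermediate
3 | 2-bromo-3,5-dimethoxy-4-(methoxymethoxy)benzaldehyde | COCOc1c(OC)cc(C=O)c(Br)c1OC | intermediate
4 | (1S,2S)-1-aryl-2-methylbut-3-enyl diisopinocampheylborinate (not isolated) | C=C[C@H](C)[C@H](OB([C@@H]2C[C@@H]3C[C@H]([C@H]2C)C3(C)C)[C@@H]2C[C@@H]3C[C@H]([C@H]2C)C3(C)C)c1cc(OC)c(OCOC)c(OC)c1Br | intermediate
5 | (1S,2S)-1-[2-bromo-3,5-dimethoxy-4-(methoxymethoxy)phenyl]-2-methylbut-3-en-1-ol | C=C[C@H](C)[C@H](O)c1cc(OC)c(OCOC)c(OC)c1Br | intermediate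
6 | TBS ether of 5 | C=C[C@H](C)[C@H](O[Si](C)(C)C(C)(C)C)c1cc(OC)c(OCOC)c(OC)c1Br | intermediate
7 | B-[(3S,4S)-4-aryl-4-(TBS-oxy)-3-methylbutyl]-9-borabicyclo[3.3.1]nonane (not isolated) | B1(C2CCCC1CCC2)CC[C@H](C)[C@H](O[Si](C)(C)C(C)(C)C)c1cc(OC)c(OCOC)c(OC)c1Br | intermediate
8 | (3S,4S)-4-[2-bromo-3,5-dimethoxy-4-(methoxymethoxy)phenyl]-4-[(tert-butyldimethylsilyl)oxy]-3-methylbutan-1-ol | OCC[C@H](C)[C@H](O[Si](C)(C)C(C)(C)C)c1cc(OC)c(OCOC)c(OC)c1Br | intermediate
9 | (3S,4S)-4-aryl-4-(TBS-oxy)-3-methylbutanoic acid | OC(=O)C[C@H](C)[C@H](O[Si](C)(C)C(C)(C)C)c1cc(OC)c(OCOC)c(OC)c1Br | intermediate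
10 | (3S,4S)-4-aryl-4-(TBS-oxy)-N-methoxy-N,3-dimethylbutanamide | CON(C)C(=O)C[C@H](C)[C@H](O[Si](C)(C)C(C)(C)C)c1cc(OC)c(OCOC)c(OC)c1Br | intermediate
11 | lithium enolate of 10 (not isolated) | CON(C)C(O[Li])=C[C@H](C)[C@H](O[Si](C)(C)C(C)(C)C)c1cc(OC)c(OCOC)c(OC)c1Br | intermediate
12 | (3S,4S)-4-aryl-4-(TBS-oxy)-N-methoxy-N,2,3-trimethylbutanamide (C2 epimers) | CON(C)C(=O)C(C)[C@H](C)[C@H](O[Si](C)(C)C(C)(C)C)c1cc(OC)c(OCOC)c(OC)c1Br | intermediate
13 | aryllithium from 12 (not isolated) | CON(C)C(=O)C(C)[C@H](C)[C@H](O[Si](C)(C)C(C)(C)C)c1cc(OC)c(OCOC)c(OC)c1[Li] | intermediate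
14 | cyclised tetrahedral lithium alkoxide, 1-(N-methoxy-N-methylamino)tetralin-1-olate (not isolated) | CC1C(O[Li])(N(C)OC)c2c(OC)c(OCOC)c(OC)cc2[C@@H](O[Si](C)(C)C(C)(C)C)[C@H]1C | intermediate
15 | (3S,4S)-4-[(tert-butyldimethylsilyl)oxy]-6,8-dimethoxy-7-(methoxymethoxy)-2,3-dimethyl-3,4-dihydronaphthalen-1(2H)-one (C2 epimers) | CC1C(=O)c2c(OC)c(OCOC)c(OC)cc2[C@@H](O[Si](C)(C)C(C)(C)C)[C@H]1C | intermediate
16 | potassium enolate of 15 (not isolated) | CC1=C(O[K])c2c(OC)c(OCOC)c(OC)cc2[C@@H](O[Si](C)(C)C(C)(C)C)[C@H]1C | intermediate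
17 | (3S,4S)-4-(TBS-oxy)-6,8-dimethoxy-7-(methoxymethoxy)-2,3-dimethyl-3,4-dihydronaphthalen-1-yl triflate | CC1=C(OS(=O)(=O)C(F)(F)F)c2c(OC)c(OCOC)c(OC)cc2[C@@H](O[Si](C)(C)C(C)(C)C)[C@H]1C | intermediate
18 | 2,6-dimethoxyphenol | COc1cccc(OC)c1O | starting material
19 | 4-bromo-2,6-dimethoxyphenol | COc1cc(Br)cc(OC)c1O | intermediate
20 | 2-(benzyloxy)-5-bromo-1,3-dimethoxybenzene | COc1cc(Br)cc(OC)c1OCc1ccccc1 | intermediate
21 | 2-[4-(benzyloxy)-3,5-dimethoxyphenyl]-4,4,5,5-tetramethyl-1,3,2-dioxaborolane | COc1cc(B2OC(C)(C)C(C)(C)O2)cc(OC)c1OCc1ccccc1 | intermediate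
22 | (3S,4S)-1-[4-(benzyloxy)-3,5-dimethoxyphenyl]-4-(TBS-oxy)-6,8-dimethoxy-7-(methoxymethoxy)-2,3-dimethyl-3,4-dihydronaphthalene | CC1=C(c2cc(OC)c(OCc3ccccc3)c(OC)c2)c2c(OC)c(OCOC)c(OC)cc2[C@@H](O[Si](C)(C)C(C)(C)C)[C@H]1C | intermediate
23 | debenzylated alkene, the 4-hydroxy-3,5-dimethoxyphenyl analogue of 22 (not isolated) | CC1=C(c2cc(OC)c(O)c(OC)c2)c2c(OC)c(OCOC)c(OC)cc2[C@@H](O[Si](C)(C)C(C)(C)C)[C@H]1C | intermediate
24 | 4-[(1S,2S,3S,4S)-4-(TBS-oxy)-6,8-dimethoxy-7-(methoxymethoxy)-2,3-dimethyl-1,2,3,4-tetrahydronaphthalen-1-yl]-2,6-dimethoxyphenol (all-cis) | C[C@H]1[C@@H](c2cc(OC)c(O)c(OC)c2)c2c(OC)c(OCOC)c(OC)cc2[C@@H](O[Si](C)(C)C(C)(C)C)[C@H]1C | intermediate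
25 | 4-[(1S,2S)-6,8-dimethoxy-7-(methoxymethoxy)-2,3-dimethyl-1,2-dihydronaphthalen-1-yl]-2,6-dimethoxyphenol (not isolated) | C[C@H]1[C@@H](c2cc(OC)c(O)c(OC)c2)c2c(OC)c(OCOC)c(OC)cc2C=C1C | intermediate
26 | 4-[(1S,2S)-7-hydroxy-6,8-dimethoxy-2,3-dimethyl-1,2-dihydronaphthalen-1-yl]-2,6-dimethoxyphenol | COc1cc([C@H]2c3c(cc(OC)c(O)c3OC)C=C(C)[C@H]2C)cc(OC)c1O | target

## Step count and risk

Total step count: 16. Longest linear sequence: 13 (steps 1–10, 14, 15, 16); the three-step ring B branch (steps 11–13) joins at step 14.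

The three steps most likely to fail:

Step 9 (Parham cyclisation). The aryllithium can be quenched by proton transfer from C2–H, or t-BuLi can attack the amide directly. The fallback sets out from 12 and comes back at 15 and avoids organolithium chemistry. The bromide of 12 is borylated (B2pin2, Pd(OAc)2/SPhos, KOAc, dioxane, 90 °C) to the aryl pinacol boronate Weinreb amide F1. The amide is reduced with i-Bu2AlH (THF, −78 °C) to the boronate aldehyde F2. Ring C is then closed by rhodium-catalysed intramolecular 1,2-addition of the arylboronate to the aldehyde ([Rh(cod)Cl]2, aq. KOH, dioxane, 60 °C) to give the cyclic benzylic alcohol F3, which Dess–Martin periodinane oxidises to tetralone 15.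

Step 14 (Suzuki coupling of the hindered enol triflate). The triflate may hydrolyse back to the ketone or transmetalate too slowly. The fallback sets out from tetralone 15 (with bromide 20) and comes back at 22, building the C1–aryl bond by carbonyl addition instead of cross-coupling. Bromide 20 is lithiated (n-BuLi, THF, −78 °C), transmetalated with CeCl3 and added to 15 to give the tertiary benzylic alcohol F4. Dehydration with the Burgess reagent (benzene, 50 °C), where only C2–H is available, gives alkene 22.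

Step 15 (hydrogenation). Pd/C may stall on the tetrasubstituted alkene or begin to cleave the benzylic C4–O bond on prolonged exposure. The fallback sets out from 22 and comes back at 24 and separates alkene saturation from deprotection. The alkene is hydrogenated with the cationic complex [Ir(cod)(PCy3)(py)]PF6 (H2 50 bar, CH2Cl2), which reduces tetrasubstituted alkenes without hydrogenolysing ethers, to the benzyl-protected all-cis tetralin F5; the wrong-face diastereomer is removed by chromatography. The benzyl group is then taken off by brief hydrogenolysis (H2 1 bar, 10% Pd/C, EtOAc) to give 24.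

## Further compounds

F1 | step 9 | (3S,4S)-4-[3,5-dimethoxy-4-(methoxymethoxy)-2-(4,4,5,5-tetramethyl-1,3,2-dioxaborolan-2-yl)phenyl]-4-(TBS-oxy)-N-methoxy-N,2,3-trimethylbutanamide | CON(C)C(=O)C(C)[C@H](C)[C@H](O[Si](C)(C)C(C)(C)C)c1cc(OC)c(OCOC)c(OC)c1B1OC(C)(C)C(C)(C)O1
F2 | step 9 | (3S,4S)-4-[3,5-dimethoxy-4-(methoxymethoxy)-2-(4,4,5,5-tetramethyl-1,3,2-dioxaborolan-2-yl)phenyl]-4-(TBS-oxy)-2,3-dimethylbutanal | O=CC(C)[C@H](C)[C@H](O[Si](C)(C)C(C)(C)C)c1cc(OC)c(OCOC)c(OC)c1B1OC(C)(C)C(C)(C)O1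
F3 | step 9 | (3S,4S)-4-(TBS-oxy)-6,8-dimethoxy-7-(methoxymethoxy)-2,3-dimethyl-1,2,3,4-tetrahydronaphthalen-1-ol (C1/C2 epimers) | CC1C(O)c2c(OC)c(OCOC)c(OC)cc2[C@@H](O[Si](C)(C)C(C)(C)C)[C@H]1C
F4 | step 14 | (3S,4S)-1-[4-(benzyloxy)-3,5-dimethoxyphenyl]-4-(TBS-oxy)-6,8-dimethoxy-7-(methoxymethoxy)-2,3-dimethyl-1,2,3,4-tetrahydronaphthalen-1-ol (C1/C2 epimers) | CC1C(O)(c2cc(OC)c(OCc3ccccc3)c(OC)c2)c2c(OC)c(OCOC)c(OC)cc2[C@@H](O[Si](C)(C)C(C)(C)C)[C@H]1C
F5 | step 15 | (1S,2S,3S,4S)-1-[4-(benzyloxy)-3,5-dimethoxyphenyl]-4-(TBS-oxy)-6,8-dimethoxy-7-(methoxymethoxy)-2,3-dimethyl-1,2,3,4-tetrahydronaphthalene | C[C@H]1[C@@H](c2cc(OC)c(OCc3ccccc3)c(OC)c2)c2c(OC)c(OCOC)c(OC)cc2[C@@H](O[Si](C)(C)C(C)(C)C)[C@H]1C
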